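## Structural features

The target is a depsidone: ring A and ring B, both benzene rings, are bridged by a diaryl ether oxygen and by an ester, which closes a seven-membered dibenzo[b,e][1,4]dioxepin-11-one, and ring B is also fused to a five-membered lactone whose sp3 carbon is a lactol (a 3-hydroxyphthalide). Ring A carries, carbon after carbon, methoxy, free hydroxyl, the ether oxygen, the ester carbonyl carbon and a methyl group, and keeps a single CH. Ring B has no hydrogen: ether oxygen, ester oxygen, methyl, phenolic hydroxyl, the phthalide carbonyl carbon and the lactol carbon follow one another. The lactol carbon is the only stereocentre, (R); it has no stereogenic neighbour, but as the cyclic form of a 2-formylbenzoic acid it can invert by ring opening. Fragile points are the aryl ester of the seven-membered ring (cleaved by base and nucleophiles), the lactol, the oxidisable phenols and, during the synthesis, the vicinal oxygen pair of ring B, across which an acyl group can migrate. The real difficulties are the unambiguous placement of six different substituents on ring B, the diaryl ether flanked by four ortho substituents, and the delivery of one enantiomer of a labile hemiacetal. The key step uses the oxygen pattern of ring B: the ether carbon and the phenol carbon are para to each other, with the ester-oxygen carbon and the methyl carbon between them on one side, which is the C4–C3–C2–C1 array of a 4-oxy-3-alkoxy-2-methylcyclobutenone, while the lactol carbon and the carboxyl-bearing carbon on the other side map onto a 2-substituted propenyl group on C4.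

## Logic of the disconnections

28 is cut at the lactol O–H, back to the O–acetyl bond of 27, and 27 is cut at the same acetyl–O bond back to 26. The stereocentre can only be set on a lactol that racemises, and only an acylal holds it, so the enantiomer is made last and everything before 26 is racemic chemistry. The forward steps demand an enzyme that tells the two lactol enantiomers apart, and a final cleavage at the acyl–oxygen bond without water or base.

26 is cut at the lactol ring C–O bond (carboxyl oxygen to acetal carbon) and at all protecting-group bonds of 24: two O–CH2OCH3, the O–C(CH3)3 of the ester and the two C–OEt of the acetal. All are acid-labile, so one operation removes them and the formyl acid closes by itself. The demand is that the aryl ester of the seven-membered ring survives aqueous acid.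

24 is cut at the ester C–O bond of the seven-membered ring (ring B oxygen to the ring A acyl carbon) to give 23, and 23 at the benzyl–oxygen bond to give 22. A 2-(2-hydroxyphenoxy)benzoic acid is pre-organised for lactonisation, and the gain is an open diaryl ether. The forward steps need neutral hydrogenolysis and neutral carboxyl activation, because an acetal, two MOM ethers and a tert-butyl ester are present.

22 is cut at the diaryl ether C–O bond between the ring B oxygen and the bromine-bearing ring A carbon, which gives 15 and 21. The oxygen belongs to ring B because the ring construction delivers it there. The ether is made before the ester so that the two adjacent ring B oxygens cannot exchange their roles by acyl migration. The demand is a C–O coupling with four ortho substituents, which is why the ring A partner carries a free ortho carboxylate.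

15 is cut at the O–Si bond (14), 14 at the aryl C–CO2tBu bond on the only CH of ring B (12), and 12 at the O–MOM bond (11). The CH lies between two directing groups, so metalation is unambiguous. This puts a demand on the protecting groups: silyl (fluoride), benzyl (hydrogen) and MOM/acetal/tert-butyl (acid) must be mutually orthogonal. For that reason the oxygen on the quaternary carbon of 8 carries a silyl group and not an acetal-type group.

11 is cut at the ring B C–C bond between the phenol carbon and the CH carbon, with the enol returned to a ketene and the ring contracted, which gives 8. One C–C bond is removed and the aromatic ring is exchanged for a four-membered ring whose substituents are set by simple carbonyl additions. The forward step needs inward rotation of the alkenyl group on ring opening.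

8 is cut at the O–Si bond and at the C–C bond between the carbinol carbon and the alkenyl carbon, to 4 and 5. The gain is a symmetrical squarate-derived dione and a three-carbon acrolein unit. The demand is attack at the ketone-like carbonyl of 4 and not at the vinylogous ester carbonyl.

4 is cut at the C–CH3 bond and at one benzyl–oxygen bond to 2, and 2 at both ester O–benzyl bonds to 1. The symmetry of 2 makes the first addition unambiguous.

21 is cut at the C–CO2H bond (19), 19 at the C–I bond (18), 18 at the O–MOM bond (17) and 17 at the benzylic C–H bonds back to the aldehyde of 16. The bromine of 16 already stands on the future ether carbon, ortho to the hydroxyl. The demand is substitution para to the methoxy group and a metalation that touches iodine but not bromine.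

## Other disconnections considered

Alternative 1: The cut removes three ring B bonds at once (ether carbon to ester-oxygen carbon, methyl carbon to phenol carbon, carboxyl-bearing carbon to lactol-bearing carbon) and the phthalide ring with them. Forward, a monovalent rhodium catalyst, [Rh(cod)2]BF4 with BINAP, would trimerise diyne A1 (a ring A aryl ynol ether tethered through a methoxy acetal ester to a trimethylsilylpropiolate) with siloxyalkyne A2 to give A3.
- In favour: it is convergent, ring B and the lactone ring form in one neutral step, and the ether oxygen is attached to ring A before ring B exists. The crowded aryl–O–aryl coupling of the chosen route (step 12) is avoided, and on this point the alternative is the better plan.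
- Against: A3 carries a C–SiMe3 group on the carbon that must become the phenol carbon, so an ipso oxidation of an aryl silane in a hexasubstituted ring is still needed, next to an acetal and a tert-butyl ester. The orientation of the unsymmetrical alkyne A2 is not fixed by the tether. The ynol ether and mixed acylal functions of A1 are hard to assemble and easily hydrolysed. The chiral ligand cannot usefully fix the acetal carbon, which becomes labile later.
- Comparison: on structure, the chosen plan fixes all ring B positions by connectivity in 8, while here one regiochemical choice rests on steric bias. On mechanism, a metal-templated [2+2+2] stands against a catalyst-free pericyclic cascade, and both are well-founded types. On step economy the ring-forming phase is equal or slightly shorter here, but the C–Si to C–O exchange, the later lactonisation and the making of A1 use up the gain.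

Alternative 2: The cut is the ring B carbon–oxygen bond to the ester oxygen, traced back to spiro ketal A5, in which the ether oxygen and the acyloxy oxygen of ring A both sit on one ring B carbon. Forward, phenolic ester A4 would be dearomatised with PhI(OAc)2 to A5. Acid would then ionise the ketal C–O(acyl) bond, the carboxylate oxygen would shift to the neighbouring ring B CH, and loss of the proton would give A6.
- In favour: the diaryl ether forms intramolecularly at an ipso carbon under mild oxidation, which is easier than the intermolecular copper coupling of the chosen route and is the better feature of this plan. The seven-membered ring arises by ring expansion and needs no separate lactonisation. Only one ring B CH is free, so the ether and ester oxygens cannot be misplaced.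
- Against: the plan does not build ring B; the pentasubstituted ring B of A4, with formyl and ester groups, must come from classical arene substitution with its regiochemical problems. Oxidation of an electron-poor acyloxyphenol bearing an aldehyde is likely to be slow. Shift of the aryloxy group instead of the acyloxy group, or hydrolysis to a quinone, can compete. A6 still holds a methyl ester and a benzyl ether to remove.
- Comparison: on structure it is equal for the ether/ester regiochemistry and weaker for ring B substitution. On mechanism, a cationic 1,2-shift is less predictable than an electrocyclisation. On step economy it is similar after the union and longer before it.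

Alternative 3: The cut is the aryl C–O bond at the ring A CH ortho to the ring A hydroxyl. Forward, depside A7 would be oxidised at a carbon anode in hexafluoroisopropanol, and the free ring B phenol oxygen would bond to that CH to give A8.
- In favour: no halogen, no metal and no pre-functionalised ring A carbon are needed, the ester is made first by simple acylation, and the ring A hydroxyl is already free. In step count this is the shortest plan and is better than the chosen one.
- Against: A7 is a monoester of the vicinal oxygen pair of ring B, so acyl migration could exchange the ether and ester positions. A8, with a free hydroxyl next to the new ether, should be oxidised more easily than A7, which invites over-oxidation to quinones. The ring B phenol is hydrogen-bonded to the formyl group and is a poor nucleophile. Spiro dienone formation by attack at other ring A positions can compete.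
- Comparison: on structure, the chosen plan fixes the ether/ester assignment before the ester exists, while here it depends on the absence of acyl shift. On mechanism, a radical-cation C–O coupling forming a seven-membered ring is less well precedented than an Ullmann coupling. On step economy the alternative is clearly better if the coupling is selective.

Key step: step 4

Assumption: the lactol centre can invert through the open formyl acid, so it is assumed that 28, released without water or base and kept cold, can be isolated with its configuration intact; it is also assumed that screening of commercial lipases finds one that acylates the (R)-lactol.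

## Route

Step 1
Reactants: 1 squaric acid (3,4-dihydroxycyclobut-3-ene-1,2-dione)
Product: 2 dibenzyl squarate [3,4-bis(benzyloxy)cyclobut-3-ene-1,2-dione]
Conditions: BnOH (4 equiv), toluene, reflux, Dean–Stark trap
Reagents that add atoms: benzyl alcohol (OCc1ccccc1)
Why: Squaric acid is a strong vinylogous acid and esterifies with alcohols when water is removed azeotropically (Fischer-type esterification without added catalyst).

Step 2
Reactants: 2 dibenzyl squarate
Product: 4 3-(benzyloxy)-4-methylcyclobut-3-ene-1,2-dione, via methyl adduct 3 (not isolated)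
Conditions: MeLi (1.05 equiv), THF, −78 °C; then aqueous HCl, CH2Cl2, 0 °C to rt
Reagents that add atoms: methyllithium ([Li]C); water (O)
Why: 1,2-Addition of MeLi to one of the two equivalent carbonyls gives carbinol 3; acid ionises the tertiary alcohol, water adds to the benzyloxy-stabilised cation and benzyl alcohol is lost (the known squarate ester to alkylcyclobutenedione sequence).

Step 3
Reactants: 5 2-bromo-3,3-diethoxyprop-1-ene; 4 3-(benzyloxy)-4-methylcyclobut-3-ene-1,2-dione
Product: 8 rac-3-(benzyloxy)-4-[(tert-butyldimethylsilyl)oxy]-4-(3,3-diethoxyprop-1-en-2-yl)-2-methylcyclobut-2-en-1-one, via vinyllithium 6 (not isolated), via lithium alkoxide 7 (not isolated)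
Conditions: t-BuLi (2.0 equiv), Et2O, −78 °C; transfer to 4 in THF, −78 °C; then TBSOTf (1.2 equiv), −78 to 0 °C; aqueous NaHCO3
Reagents that add atoms: tert-butyldimethylsilyl trifluoromethanesulfonate (CC(C)(C)[Si](C)(C)OS(=O)(=O)C(F)(F)F)
Why: Bromine–lithium exchange gives the 2-lithioacrolein acetal, which adds to the carbonyl next to the benzyloxy-bearing carbon, because the other carbonyl is deactivated as a vinylogous ester. The lithium alkoxide is silylated in the same flask, so the base-sensitive carbinol is never handled; the new quaternary centre is racemic and disappears in step 4.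

Step 4
Reactants: 8 rac-3-(benzyloxy)-4-[(tert-butyldimethylsilyl)oxy]-4-(3,3-diethoxyprop-1-en-2-yl)-2-methylcyclobut-2-en-1-one
Product: 11 3-(benzyloxy)-4-[(tert-butyldimethylsilyl)oxy]-5-(diethoxymethyl)-2-methylphenol, via dienylketene 9 (not isolated), via cyclohexadienone 10 (not isolated)
Conditions: degassed toluene (0.02 M), 110 °C, argon
Reagents that add atoms: none
Why: Heat opens the cyclobutenone by a conrotatory 4π electrocyclic cleavage of the C1–C4 bond to dienylketene 9. The silyloxy group on C4 is a donor and should turn outward, so the diethoxypropenyl group turns inward next to the ketene carbon. A disrotatory 6π electrocyclisation then joins the ketene carbon to the terminal CH2 of the alkene, which is the ring B bond between the future phenol carbon and the future carboxyl-bearing carbon, and closes ring B as cyclohexadienone 10. Enolisation of 10 gives phenol 11; ring-strain release drives the opening and aromatisation drives the end. The closest known reaction type is the thermal ring expansion of 4-alkenyl-4-oxycyclobutenones to hydroquinone derivatives (Moore rearrangement). No stereocentre is formed and the racemic carbinol centre of 8 is lost. The step needs torquoselectivity, which the oxygen donor on C4 secures, and closure onto the alkene in preference to interception of the ketene, which dilution and exclusion of nucleophiles secure; the places of methyl, benzyloxy, silyloxy and acetal follow from the connectivity of 8 and cannot scramble.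

Step 5
Reactants: 11 3-(benzyloxy)-4-[(tert-butyldimethylsilyl)oxy]-5-(diethoxymethyl)-2-methylphenol
Product: 12 [2-(benzyloxy)-6-(diethoxymethyl)-4-(methoxymethoxy)-3-methylphenoxy](tert-butyl)dimethylsilane
Conditions: MOMCl, i-Pr2NEt, CH2Cl2, 0 °C to rt
Reagents that add atoms: chloromethyl methyl ether (COCCl)
Why: O-Alkylation of the only free phenol under basic conditions that leave the acetal and silyl ether intact; the MOM ether also serves as the directing group for step 6.

Step 6
Reactants: 12 [2-(benzyloxy)-6-(diethoxymethyl)-4-(methoxymethoxy)-3-methylphenoxy](tert-butyl)dimethylsilane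
Product: 14 tert-butyl 4-(benzyloxy)-3-[(tert-butyldimethylsilyl)oxy]-2-(diethoxymethyl)-6-(methoxymethoxy)-5-methylbenzoate, via aryllithium 13 (not isolated)
Conditions: n-BuLi (1.3 equiv), THF, 0 °C; then Boc2O, −78 °C to rt; water
Reagents that add atoms: di-tert-butyl dicarbonate (CC(C)(C)OC(=O)OC(=O)OC(C)(C)C)
Why: Directed ortho-metalation: the only ring CH lies between the MOM ether and the acetal, whose oxygens cooperate in binding lithium, and the aryllithium is acylated by Boc2O to the tert-butyl ester.

Step 7
Reactants: 14 tert-butyl 4-(benzyloxy)-3-[(tert-butyldimethylsilyl)oxy]-2-(diethoxymethyl)-6-(methoxymethoxy)-5-methylbenzoate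
Product: 15 tert-butyl 4-(benzyloxy)-2-(diethoxymethyl)-3-hydroxy-6-(methoxymethoxy)-5-methylbenzoate
Conditions: Bu4NF (1.1 equiv), THF, 0 °C; aqueous NH4Cl
Reagents that add atoms: none
Why: Fluoride cleaves the aryl silyl ether selectively; acetal, MOM ether, benzyl ether and the hindered tert-butyl ester are inert to fluoride.

Step 8
Reactants: 16 5-bromovanillin (3-bromo-4-hydroxy-5-methoxybenzaldehyde)
Product: 17 2-bromo-6-methoxy-4-methylphenol
Conditions: Et3SiH (2.5 equiv), CF3CO2H, CH2Cl2, 0 °C to rt
Reagents that add atoms: none
Why: Ionic hydrogenation: the para-hydroxyl stabilises the benzylic cation, so hydride transfer from the silane takes the aldehyde through the benzyl alcohol to the methyl group without touching the aryl bromide.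

Step 9
Reactants: 17 2-bromo-6-methoxy-4-methylphenol
Product: 18 1-bromo-3-methoxy-2-(methoxymethoxy)-5-methylbenzene
Conditions: MOMCl, i-Pr2NEt, CH2Cl2, 0 °C to rt
Reagents that add atoms: chloromethyl methyl ether (COCCl)
Why: Standard O-alkylation of the phenol; the MOM group is stable to the metal reagents, base and hydrogenolysis ahead and leaves in the final acid step.

Step 10
Reactants: 18 1-bromo-3-methoxy-2-(methoxymethoxy)-5-methylbenzene
Product: 19 3-bromo-2-iodo-5-methoxy-4-(methoxymethoxy)-1-methylbenzene
Conditions: N-iodosuccinimide (1.1 equiv), (CF3)2CHOH, 0 °C to rt, dark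
Reagents that add atoms: N-iodosuccinimide (O=C1CCC(=O)N1I)
Why: Electrophilic aromatic iodination para to the methoxy group, the strongest director with a free para position; the other CH is ortho to that group and screened by its methyl. The fluorinated alcohol activates the reagent without added acid, so the MOM ether should survive.

Step 11
Reactants: 19 3-bromo-2-iodo-5-methoxy-4-(methoxymethoxy)-1-methylbenzene
Product: 21 2-bromo-4-methoxy-3-(methoxymethoxy)-6-methylbenzoic acid, via arylmagnesium chloride 20 (not isolated)
Conditions: i-PrMgCl·LiCl (1.1 equiv), THF, −40 °C; CO2 gas, −40 to 0 °C; cold dilute HCl to pH 3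
Reagents that add atoms: carbon dioxide (O=C=O)
Why: Iodine–magnesium exchange is far faster than bromine–magnesium exchange, so only the C–I bond is metalated; the ortho-bromoarylmagnesium is stable at low temperature and is carboxylated by CO2.

Step 12
Reactants: 15 tert-butyl 4-(benzyloxy)-2-(diethoxymethyl)-3-hydroxy-6-(methoxymethoxy)-5-methylbenzoate; 21 2-bromo-4-methoxy-3-(methoxymethoxy)-6-methylbenzoic acid
Product: 22 2-[2-(benzyloxy)-5-(tert-butoxycarbonyl)-6-(diethoxymethyl)-4-(methoxymethoxy)-3-methylphenoxy]-4-methoxy-3-(methoxymethoxy)-6-methylbenzoic acid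
Conditions: CuI (0.3 equiv), Cs2CO3 (3 equiv), DMF, 110 °C, argon; cold aqueous citric acid to pH 4–5
Reagents that add atoms: none
Why: Ullmann diaryl ether synthesis accelerated by the ortho carboxylate of 21, which binds copper and delivers it to the neighbouring C–Br bond. Making the ether before the ester fixes which of the two adjacent ring B oxygens carries the ring A carbon; all protecting groups are stable to carbonate.

Step 13
Reactants: 22 2-[2-(benzyloxy)-5-(tert-butoxycarbonyl)-6-(diethoxymethyl)-4-(methoxymethoxy)-3-methylphenoxy]-4-methoxy-3-(methoxymethoxy)-6-methylbenzoic acid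
Product: 23 2-[5-(tert-butoxycarbonyl)-6-(diethoxymethyl)-2-hydroxy-4-(methoxymethoxy)-3-methylphenoxy]-4-methoxy-3-(methoxymethoxy)-6-methylbenzoic acid
Conditions: H2 (1 atm), Pd on carbon (10 wt% Pd), EtOAc, rt
Reagents that add atoms: none
Why: Hydrogenolysis of the single benzyl ether; no aryl halide is left, and MOM ethers, acetal, tert-butyl ester and the diaryl ether are inert under neutral conditions.

Step 14
Reactants: 23 2-[5-(tert-butoxycarbonyl)-6-(diethoxymethyl)-2-hydroxy-4-(methoxymethoxy)-3-methylphenoxy]-4-methoxy-3-(methoxymethoxy)-6-methylbenzoic acid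
Product: 24 tert-butyl 6-(diethoxymethyl)-3-methoxy-4,8-bis(methoxymethoxy)-1,9-dimethyl-11-oxo-11H-dibenzo[b,e][1,4]dioxepine-7-carboxylate
Conditions: DCC (1.2 equiv), DMAP (0.1 equiv), CH2Cl2 (0.005 M), 0 °C to rt
Reagents that add atoms: none
Why: Steglich-type lactonisation: the diaryl ether hinge holds the phenol next to the activated carboxyl, so the seven-membered aryl ester closes under neutral conditions that spare all acid-labile groups. The only free hydroxyl is the one ortho to the ether oxygen on ring B.

Step 15
Reactants: 24 tert-butyl 6-(diethoxymethyl)-3-methoxy-4,8-bis(methoxymethoxy)-1,9-dimethyl-11-oxo-11H-dibenzo[b,e][1,4]dioxepine-7-carboxylate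
Product: 26 rac-1,4,11-trihydroxy-10-methoxy-5,8-dimethyl-1H-isobenzofuro[4,5-b][1,4]benzodioxepine-3,7-dione, via formyl acid 25 (not isolated)
Conditions: CF3CO2H–H2O (9:1), 0 °C to rt
Reagents that add atoms: water (O)
Why: Acid cleaves the tert-butyl ester, both MOM ethers and the diethyl acetal in one operation, and the resulting 2-formylbenzoic acid closes to the lactol. The lactol forms as the racemate, and aryl esters are stable to this acid.

Step 16
Reactants: 26 rac-1,4,11-trihydroxy-10-methoxy-5,8-dimethyl-1H-isobenzofuro[4,5-b][1,4]benzodioxepine-3,7-dione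
Product: 27 (1R)-4,11-dihydroxy-10-methoxy-5,8-dimethyl-3,7-dioxo-1,3-dihydro-7H-isobenzofuro[4,5-b][1,4]benzodioxepin-1-yl acetate
Conditions: immobilised Burkholderia cepacia lipase, vinyl acetate (5 equiv), Et3N (0.1 equiv), 2-methyltetrahydrofuran, 40 °C
Reagents that add atoms: vinyl acetate (CC(=O)OC=C)
Why: Lipase-catalysed dynamic kinetic acetylation of a cyclic hemiacetal: the lactol enantiomers interconvert through the open formyl acid, helped by the catalytic amine, while the enzyme acetylates one of them irreversibly. The chiral active site sets the (R) centre, and the acylal can no longer ring-open.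

Step 17
Reactants: 27 (1R)-4,11-dihydroxy-10-methoxy-5,8-dimethyl-3,7-dioxo-1,3-dihydro-7H-isobenzofuro[4,5-b][1,4]benzodioxepin-1-yl acetate
Product: 28 (1R)-1,4,11-trihydroxy-10-methoxy-5,8-dimethyl-1H-isobenzofuro[4,5-b][1,4]benzodioxepine-3,7-dione
Conditions: immobilised Burkholderia cepacia lipase, n-BuOH (5 equiv), dry 2-methyltetrahydrofuran, 20 °C; filtration, evaporation below 20 °C
Reagents that add atoms: none
Why: Lipase-catalysed alcoholysis breaks the acyl–oxygen bond, so the stereocentre is not touched. The same enzyme preference removes the acetate from the (R) isomer, and the absence of water and base suppresses ring-chain racemisation of the product.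

## Compound list

1 | squaric acid (3,4-dihydroxycyclobut-3-ene-1,2-dione) | O=C1C(O)=C(O)C1=O | starting material
2 | dibenzyl squarate [3,4-bis(benzyloxy)cyclobut-3-ene-1,2-dione] | O=C1C(OCc2ccccc2)=C(OCc2ccccc2)C1=O | intermediate
3 | rac-2,3-bis(benzyloxy)-4-hydroxy-4-methylcyclobut-2-en-1-one | CC1(O)C(OCc2ccccc2)=C(OCc2ccccc2)C1=O | intermediate
4 | 3-(benzyloxy)-4-methylcyclobut-3-ene-1,2-dione | CC1=C(OCc2ccccc2)C(=O)C1=O | intermediate
5 | 2-bromo-3,3-diethoxyprop-1-ene | CCOC(OCC)C(Br)=C | starting material
6 | (3,3-diethoxyprop-1-en-2-yl)lithium | [Li]C(=C)C(OCC)OCC | intermediate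
7 | lithium rac-2-(benzyloxy)-1-(3,3-diethoxyprop-1-en-2-yl)-3-methyl-4-oxocyclobut-2-en-1-olate | CC1=C(OCc2ccccc2)C([O-])(C(=C)C(OCC)OCC)C1=O.[Li+] | intermediate
8 | rac-3-(benzyloxy)-4-[(tert-butyldimethylsilyl)oxy]-4-(3,3-diethoxyprop-1-en-2-yl)-2-methylcyclobut-2-en-1-one | CC1=C(OCc2ccccc2)C(O[Si](C)(C)C(C)(C)C)(C(=C)C(OCC)OCC)C1=O | intermediate
9 | (3Z)-3-(benzyloxy)-4-[(tert-butyldimethylsilyl)oxy]-5-(diethoxymethyl)-2-methylhexa-1,3,5-trien-1-one | O=C=C(C)/C(OCc1ccccc1)=C(/O[Si](C)(C)C(C)(C)C)C(=C)C(OCC)OCC | intermediate
10 | 3-(benzyloxy)-4-[(tert-butyldimethylsilyl)oxy]-5-(diethoxymethyl)-2-methylcyclohexa-2,4-dien-1-one | CC1=C(OCc2ccccc2)C(O[Si](C)(C)C(C)(C)C)=C(C(OCC)OCC)CC1=O | intermediate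
11 | 3-(benzyloxy)-4-[(tert-butyldimethylsilyl)oxy]-5-(diethoxymethyl)-2-methylphenol | Cc1c(O)cc(C(OCC)OCC)c(O[Si](C)(C)C(C)(C)C)c1OCc1ccccc1 | intermediate
12 | [2-(benzyloxy)-6-(diethoxymethyl)-4-(methoxymethoxy)-3-methylphenoxy](tert-butyl)dimethylsilane | Cc1c(OCOC)cc(C(OCC)OCC)c(O[Si](C)(C)C(C)(C)C)c1OCc1ccccc1 | intermediate
13 | {4-(benzyloxy)-3-[(tert-butyldimethylsilyl)oxy]-2-(diethoxymethyl)-6-(methoxymethoxy)-5-methylphenyl}lithium | Cc1c(OCOC)c([Li])c(C(OCC)OCC)c(O[Si](C)(C)C(C)(C)C)c1OCc1ccccc1 | intermediate
14 | tert-butyl 4-(benzyloxy)-3-[(tert-butyldimethylsilyl)oxy]-2-(diethoxymethyl)-6-(methoxymethoxy)-5-methylbenzoate | Cc1c(OCOC)c(C(=O)OC(C)(C)C)c(C(OCC)OCC)c(O[Si](C)(C)C(C)(C)C)c1OCc1ccccc1 | intermediate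
15 | tert-butyl 4-(benzyloxy)-2-(diethoxymethyl)-3-hydroxy-6-(methoxymethoxy)-5-methylbenzoate | Cc1c(OCOC)c(C(=O)OC(C)(C)C)c(C(OCC)OCC)c(O)c1OCc1ccccc1 | intermediate
16 | 5-bromovanillin (3-bromo-4-hydroxy-5-methoxybenzaldehyde) | COc1cc(C=O)cc(Br)c1O | starting material
17 | 2-bromo-6-methoxy-4-methylphenol | COc1cc(C)cc(Br)c1O | intermediate
18 | 1-bromo-3-methoxy-2-(methoxymethoxy)-5-methylbenzene | COCOc1c(Br)cc(C)cc1OC | intermediate
19 | 3-bromo-2-iodo-5-methoxy-4-(methoxymethoxy)-1-methylbenzene | COCOc1c(Br)c(I)c(C)cc1OC | intermediate
20 | [2-bromo-4-methoxy-3-(methoxymethoxy)-6-methylphenyl]magnesium chloride | COCOc1c(Br)c([Mg]Cl)c(C)cc1OC | intermediate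
21 | 2-bromo-4-methoxy-3-(methoxymethoxy)-6-methylbenzoic acid | COCOc1c(OC)cc(C)c(C(=O)O)c1Br | intermediate
22 | 2-[2-(benzyloxy)-5-(tert-butoxycarbonyl)-6-(diethoxymethyl)-4-(methoxymethoxy)-3-methylphenoxy]-4-methoxy-3-(methoxymethoxy)-6-methylbenzoic acid | COCOc1c(OC)cc(C)c(C(=O)O)c1Oc1c(OCc2ccccc2)c(C)c(OCOC)c(C(=O)OC(C)(C)C)c1C(OCC)OCC | intermediate
23 | 2-[5-(tert-butoxycarbonyl)-6-(diethoxymethyl)-2-hydroxy-4-(methoxymethoxy)-3-methylphenoxy]-4-methoxy-3-(methoxymethoxy)-6-methylbenzoic acid | COCOc1c(OC)cc(C)c(C(=O)O)c1Oc1c(O)c(C)c(OCOC)c(C(=O)OC(C)(C)C)c1C(OCC)OCC | intermediate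
24 | tert-butyl 6-(diethoxymethyl)-3-methoxy-4,8-bis(methoxymethoxy)-1,9-dimethyl-11-oxo-11H-dibenzo[b,e][1,4]dioxepine-7-carboxylate | COc1cc(C)c2c(c1OCOC)Oc1c(c(C)c(OCOC)c(C(=O)OC(C)(C)C)c1C(OCC)OCC)OC2=O | intermediate
25 | 6-formyl-4,8-dihydroxy-3-methoxy-1,9-dimethyl-11-oxo-11H-dibenzo[b,e][1,4]dioxepine-7-carboxylic acid | COc1cc(C)c2c(c1O)Oc1c(c(C)c(O)c(C(=O)O)c1C=O)OC2=O | intermediate
26 | rac-1,4,11-trihydroxy-10-methoxy-5,8-dimethyl-1H-isobenzofuro[4,5-b][1,4]benzodioxepine-3,7-dione | COc1cc(C)c2c(c1O)Oc1c(c(C)c(O)c3c1C(O)OC3=O)OC2=O | intermediate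
27 | (1R)-4,11-dihydroxy-10-methoxy-5,8-dimethyl-3,7-dioxo-1,3-dihydro-7H-isobenzofuro[4,5-b][1,4]benzodioxepin-1-yl acetate | COc1cc(C)c2c(c1O)Oc1c(c(C)c(O)c3c1[C@H](OC(C)=O)OC3=O)OC2=O | intermediate
28 | (1R)-1,4,11-trihydroxy-10-methoxy-5,8-dimethyl-1H-isobenzofuro[4,5-b][1,4]benzodioxepine-3,7-dione | COc1cc(C)c2c(c1O)Oc1c(c(C)c(O)c3c1[C@H](O)OC3=O)OC2=O | target

## Step count and least certain steps

Total step count: 17. Longest linear sequence: 13 steps (steps 1–7 and 12–17); the ring A branch has 4 steps (8–11).

Step 4 (key step). The 6π closure of the crowded dienylketene 9 may be slow, so the ketene could be used up by dimerisation or by traces of nucleophiles, and the acetal could lose ethanol on hot glass. The fallback moves the differentiation of the two ring oxygens to after the ring expansion: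
- It sets out from lithium alkoxide 7, which is protonated with aqueous NH4Cl instead of being silylated, to give rac-3-(benzyloxy)-4-(3,3-diethoxyprop-1-en-2-yl)-4-hydroxy-2-methylcyclobut-2-en-1-one F1.
- F1 carries the smaller free hydroxyl, the classical substrate type for this ring expansion. Heating in degassed toluene should give 2-(benzyloxy)-6-(diethoxymethyl)-3-methylbenzene-1,4-diol F2.
- F2 is protected at once at its less hindered hydroxyl (MOMCl, 1 equiv, i-Pr2NEt, −20 °C) to give 2-(benzyloxy)-6-(diethoxymethyl)-4-(methoxymethoxy)-3-methylphenol F3.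
- Silylation of F3 (TBSCl, imidazole, DMF) returns to the route at 12.

Step 12. With four ortho substituents the C–O bond formation may stall, and then hydrodebromination or protodecarboxylation of 21 would take over; the free acid could also cost the acetal during acidic work-up. The fallback changes metal, mechanism and substrate:
- It sets out from 21, which is esterified (BnBr, K2CO3, DMF) to benzyl 2-bromo-4-methoxy-3-(methoxymethoxy)-6-methylbenzoate F4.
- F4 is coupled with 15 by zerovalent palladium catalysis (Pd2(dba)3, 2-di-tert-butylphosphino-2',4',6'-triisopropylbiphenyl, K3PO4, toluene, 100 °C) to benzyl 2-[2-(benzyloxy)-5-(tert-butoxycarbonyl)-6-(diethoxymethyl)-4-(methoxymethoxy)-3-methylphenoxy]-4-methoxy-3-(methoxymethoxy)-6-methylbenzoate F5.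
- Hydrogenolysis of F5 (H2, Pd on carbon, EtOAc) removes the benzyl ester and the benzyl ether together and returns to the route at 23.

Step 6. Deprotonation at the benzylic CH2 of the benzyl ether, attack of the base at silicon, or incomplete metalation of the crowded CH may compete. The fallback replaces C–H metalation by halogenation and halogen–metal exchange:
- It sets out from 12, which is brominated at its only ring CH (N-bromosuccinimide, NaHCO3, MeCN, 0 °C) to [2-(benzyloxy)-5-bromo-6-(diethoxymethyl)-4-(methoxymethoxy)-3-methylphenoxy](tert-butyl)dimethylsilane F6.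
- Bromine–lithium exchange on F6 (n-BuLi, THF, −78 °C) gives 13 at a temperature where the benzyl ether and the silyl ether are not attacked; Boc2O then returns to the route at 14.

Step 10. Iodination at the CH between bromine and methyl may be sluggish, which would allow attack at the other CH or loss of the MOM group if acid has to be added. The fallback replaces halogenation–metalation by Friedel–Crafts-type formylation and oxidation on an acid-stable ester:
- It sets out from 17, which is acetylated (Ac2O, pyridine) to 2-bromo-6-methoxy-4-methylphenyl acetate F7.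
- Rieche formylation of F7 para to the methoxy group (Cl2CHOMe, TiCl4, CH2Cl2, 0 °C) gives 2-bromo-3-formyl-6-methoxy-4-methylphenyl acetate F8.
- Methanolysis of F8 (K2CO3, MeOH) gives 2-bromo-3-hydroxy-4-methoxy-6-methylbenzaldehyde F9.
- MOM protection of F9 (MOMCl, i-Pr2NEt) gives 2-bromo-4-methoxy-3-(methoxymethoxy)-6-methylbenzaldehyde F10.
- Pinnick oxidation of F10 (NaClO2, NaH2PO4, 2-methylbut-2-ene, t-BuOH–H2O) returns to the route at 21.

Step 16. The crowded, poorly soluble lactol may be acylated too slowly or with the wrong enantiomer preference, or racemisation may not keep pace with acylation. The fallback replaces asymmetric catalysis by separation of a configurationally stable derivative: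
- It sets out from 26, which is peracetylated (Ac2O, pyridine, DMAP) to rac-10-methoxy-5,8-dimethyl-3,7-dioxo-1,3-dihydro-7H-isobenzofuro[4,5-b][1,4]benzodioxepine-1,4,11-triyl triacetate F11.
- Preparative chromatography of F11 on a chiral stationary phase gives (1R)-10-methoxy-5,8-dimethyl-3,7-dioxo-1,3-dihydro-7H-isobenzofuro[4,5-b][1,4]benzodioxepine-1,4,11-triyl triacetate F12.
- Lipase-catalysed alcoholysis of F12 (n-BuOH, dry 2-methyltetrahydrofuran, 20 °C) removes all three acetates and returns to the route at 28. Deacylation is much easier for a hydrolase than acylation of a hindered hemiacetal and needs no enantioselectivity at this point.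

## Further compounds

F1 | step 4 | rac-3-(benzyloxy)-4-(3,3-diethoxyprop-1-en-2-yl)-4-hydroxy-2-methylcyclobut-2-en-1-one | CC1=C(OCc2ccccc2)C(O)(C(=C)C(OCC)OCC)C1=O
F2 | step 4 | 2-(benzyloxy)-6-(diethoxymethyl)-3-methylbenzene-1,4-diol | Cc1c(O)cc(C(OCC)OCC)c(O)c1OCc1ccccc1
F3 | step 4 | 2-(benzyloxy)-6-(diethoxymethyl)-4-(methoxymethoxy)-3-methylphenol | Cc1c(OCOC)cc(C(OCC)OCC)c(O)c1OCc1ccccc1
F4 | step 12 | benzyl 2-bromo-4-methoxy-3-(methoxymethoxy)-6-methylbenzoate | COCOc1c(OC)cc(C)c(C(=O)OCc2ccccc2)c1Br
F5 | step 12 | benzyl 2-[2-(benzyloxy)-5-(tert-butoxycarbonyl)-6-(diethoxymethyl)-4-(methoxymethoxy)-3-methylphenoxy]-4-methoxy-3-(methoxymethoxy)-6-methylbenzoate | COCOc1c(OC)cc(C)c(C(=O)OCc2ccccc2)c1Oc1c(OCc2ccccc2)c(C)c(OCOC)c(C(=O)OC(C)(C)C)c1C(OCC)OCC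
F6 | step 6 | [2-(benzyloxy)-5-bromo-6-(diethoxymethyl)-4-(methoxymethoxy)-3-methylphenoxy](tert-butyl)dimethylsilane | Cc1c(OCOC)c(Br)c(C(OCC)OCC)c(O[Si](C)(C)C(C)(C)C)c1OCc1ccccc1
F7 | step 10 | 2-bromo-6-methoxy-4-methylphenyl acetate | COc1cc(C)cc(Br)c1OC(C)=O
F8 | step 10 | 2-bromo-3-formyl-6-methoxy-4-methylphenyl acetate | COc1cc(C)c(C=O)c(Br)c1OC(C)=O
F9 | step 10 | 2-bromo-3-hydroxy-4-methoxy-6-methylbenzaldehyde | COc1cc(C)c(C=O)c(Br)c1O
F10 | step 10 | 2-bromo-4-methoxy-3-(methoxymethoxy)-6-methylbenzaldehyde | COCOc1c(OC)cc(C)c(C=O)c1Br
F11 | step 16 | rac-10-methoxy-5,8-dimethyl-3,7-dioxo-1,3-dihydro-7H-isobenzofuro[4,5-b][1,4]benzodioxepine-1,4,11-triyl triacetate | COc1cc(C)c2c(c1OC(C)=O)Oc1c(c(C)c(OC(C)=O)c3c1C(OC(C)=O)OC3=O)OC2=O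
F12 | step 16 | (1R)-10-methoxy-5,8-dimethyl-3,7-dioxo-1,3-dihydro-7H-isobenzofuro[4,5-b][1,4]benzodioxepine-1,4,11-triyl triacetate | COc1cc(C)c2c(c1OC(C)=O)Oc1c(c(C)c(OC(C)=O)c3c1[C@H](OC(C)=O)OC3=O)OC2=O
A1 | alternative 1 | rac-tert-butyl 4-methoxy-2-({3-methoxy-3-[(3-(trimethylsilyl)prop-2-ynoyl)oxy]prop-1-yn-1-yl}oxy)-3-(methoxymethoxy)-6-methylbenzoate | COc1cc(C)c(C(=O)OC(C)(C)C)c(OC#CC(OC)OC(=O)C#C[Si](C)(C)C)c1OCOC
A2 | alternative 1 | triisopropyl(prop-1-yn-1-yloxy)silane | CC#CO[Si](C(C)C)(C(C)C)C(C)C
A3 | alternative 1 | rac-tert-butyl 4-methoxy-2-{[3-methoxy-6-methyl-1-oxo-5-(triisopropylsilyloxy)-7-(trimethylsilyl)-1,3-dihydroisobenzofuran-4-yl]oxy}-3-(methoxymethoxy)-6-methylbenzoate | COc1cc(C)c(C(=O)OC(C)(C)C)c(Oc2c(O[Si](C(C)C)(C(C)C)C(C)C)c(C)c([Si](C)(C)C)c3c2C(OC)OC3=O)c1OCOC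
A4 | alternative 2 | methyl 3-{[3-(benzyloxy)-2-hydroxy-4-methoxy-6-methylbenzoyl]oxy}-2-formyl-6-hydroxy-5-methylbenzoate | COc1cc(C)c(C(=O)Oc2cc(C)c(O)c(C(=O)OC)c2C=O)c(O)c1OCc1ccccc1
A5 | alternative 2 | rac-methyl 8'-(benzyloxy)-2-formyl-7'-methoxy-5,5'-dimethyl-4,4'-dioxo-4'H-spiro[cyclohexa-2,5-diene-1,2'-[1,3]benzodioxine]-3-carboxylate | COc1cc(C)c2c(c1OCc1ccccc1)OC1(OC2=O)C=C(C)C(=O)C(C(=O)OC)=C1C=O
A6 | alternative 2 | methyl 4-(benzyloxy)-6-formyl-8-hydroxy-3-methoxy-1,9-dimethyl-11-oxo-11H-dibenzo[b,e][1,4]dioxepine-7-carboxylate | COc1cc(C)c2c(c1OCc1ccccc1)Oc1c(c(C)c(O)c(C(=O)OC)c1C=O)OC2=O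
A7 | alternative 3 | tert-butyl 2-formyl-3-hydroxy-4-[(5-hydroxy-4-methoxy-2-methylbenzoyl)oxy]-6-(methoxymethoxy)-5-methylbenzoate | COc1cc(C)c(C(=O)Oc2c(C)c(OCOC)c(C(=O)OC(C)(C)C)c(C=O)c2O)cc1O
A8 | alternative 3 | tert-butyl 6-formyl-4-hydroxy-3-methoxy-8-(methoxymethoxy)-1,9-dimethyl-11-oxo-11H-dibenzo[b,e][1,4]dioxepine-7-carboxylate | COc1cc(C)c2c(c1O)Oc1c(c(C)c(OCOC)c(C(=O)OC(C)(C)C)c1C=O)OC2=O
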